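The runs stem from a simulated flask on assumed constants, noise included.

If two reactants go in at equal charge and the target still stalls, do a subtraction first.

| setting | alder | cedar | flask |
|---|---|---|---|
| starting material | 12 mM | 12 mM | 12 mM |
| second substrate | 12 mM | 18 mM | 12.0 mM |
| protic impurity | 2.4 mM | 2.4 mM | 2.40 mM |
| free enzyme | 1.2 µM | 1.2 µM | 1.2 µM |
| temperature | 40 °C | 46 °C | 40 °C |
| remark | the very flask that is asked about, followed so far | run made earlier |  |
| time |  |  | 8.0 d |

| run | time / d | target / % | starting material / % |
|---|---|---|---|
| alder | 1.04 | 57.0 | 32.6 |
| alder | 3.00 | 74.6 | 20.0 |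
| alder | 5.00 | 77.5 | 16.8 |
| alder | 8.00 | 79.2 | 16.2 |
| cedar | 0.417 | 52.3 | 34.0 |
| cedar | 1.04 | 77.1 | 16.9 |
| cedar | 2.08 | 89.3 | 8.9 |
| cedar | 3.00 | 94.4 | 5.6 |

(each reading ± 0.5 percentage points)

- green: at 8.0 d add second substrate, 50.0% of the amount charged, then wait 15 d
- blue: change nothing and wait 15 d more
- red: at 8.0 d raise the temperature by 10 K, then wait 15 d
- grey: at 8.0 d take out 90% of the target then present, then wait 15 d
- amber: at 8.0 d add free enzyme, 100% of the amount charged, then wait 15 d

- target, in percent of the starting material first charged, at 8.0 d
- the option that brings most further target ("none" if no option brings more than 2 percentage points) (green / blue / red / grey / amber / none)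
- target present, with what was taken out counted in, in percent of the starting material first charged, after green
- target present, with what was taken out counted in, in percent of the starting material first charged, after grey

- what is taken out of target is counted as made
- additions bring no volume worth counting

1. The puzzle. In alder, which is this flask followed so far, second substrate stands at 1.00 of the starting material charge. Yet from 5.00 d to 8.00 d target creeps from 77.5% to 79.2%, with 16.2% of the starting material still read.

2. The reckoning, which is mine. Assume second substrate leaves in two ways, one for each target made and one for each protic impurity quenched. Its rate of loss is then the sum of those two rates. Divide through by that rate and time drops out: target made equals second substrate lost minus impurity quenched.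

3. So this flask has a usable share of 80.0%, second substrate charge minus protic impurity charge, as a fraction of the starting material charge. Second substrate is the limiting reagent in this flask.

4. Check it. The last alder reading sits 0.8 percentage points below that share. Cedar, with a usable share of 130%, reads 94.4% at 3.00 d, though it ran hotter, at 46 °C.

5. Use it. Green lifts the share to 130%, past the whole charge, so I expect green to win and to approach complete conversion. Grey adds no second substrate, so I expect about 80.0% there.

6. The forecast gives 79.2% now, green as best, 99.5% after green and 80% after grey, on this ground: “The alder run is therefore simply out of second substrate.”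

7. The flask gives 79.3% and green as best, adding 21 points, with 99.9% after green and 80.0% after grey.

    second substrate + starting complex ⇌ ternary complex (K = 130 M⁻¹, k = 2.60 × 10⁵ M⁻¹ h⁻¹, Ea = 42.0 kJ mol⁻¹, ΔH = −67.0 kJ mol⁻¹)
    free enzyme → unfolded enzyme (k = 0.00315 h⁻¹, Ea = 205 kJ mol⁻¹)
    second substrate + protic impurity → quenched reagent (k = 42.6 M⁻¹ h⁻¹, Ea = 62.0 kJ mol⁻¹)
    starting material + free enzyme ⇌ starting complex (K = 64.5 M⁻¹, k = 8.40 × 10⁵ M⁻¹ h⁻¹, Ea = 44.0 kJ mol⁻¹, ΔH = −34.0 kJ mol⁻¹)
    ternary complex → free enzyme + target (k = 4100 h⁻¹, Ea = 78.0 kJ mol⁻¹)
    starting material ⇌ dormant form (K = 0.270, k = 0.0682 h⁻¹, Ea = 97.0 kJ mol⁻¹, ΔH = 23.0 kJ mol⁻¹)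
    (constants at 40 °C)

8. At 8.00 d this flask still holds 0.671% of its charged second substrate free, and its target stands 0.70 points under the usable share. A neighbour flask charged with 0.400 equiv of second substrate has a usable share of 20.0%, yet it gives 23.6%. Its second substrate is down to 0%, while 18% of its protic impurity remains. Put that neighbour's 1.97 mM of quenched reagent in place of its impurity charge and its share becomes 23.6%.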